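Everything rests on a hidden symmetry: the oxygen on C1 of ring A (the methoxy ring) and the oxygen on C2' of ring B (the phenol ring) both sit ortho to the C6–O–C1' bridge, so joining the C1 oxygen to C2' gives centrosymmetric 1,3,6,8-tetrabromodibenzo-p-dioxin, whose two rings are identical. The route builds this tricycle and then cuts one aryl–O bond: a 4-methoxybenzyl alkoxide attacks C4a (equivalent to C9a), and the expelled phenoxide is methylated in the same flask. In one operation the rings become ring B (masked OH on C2') and ring A (OMe on C1); acid then frees the phenol.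

Key step: step 3

Remark: the four starting materials are assumed to be commercial, and the target has no stereocentre. An ortho-iodo handle is used so that both C–O bonds of the tricycle form at one defined ortho carbon under mild copper catalysis. The tetrabromodibenzodioxin is treated as a potent toxin: steps 2 and 3 are run in closed equipment and all residues are destroyed as halogenated waste.

Step 1
Reactants: 1 2,4-dibromophenol; 2 N-iodosuccinimide
Product: 3 2,4-dibromo-6-iodophenol
Conditions: NIS (1.05 equiv), TsOH·H2O (10 mol %), MeCN, 0 °C → rt, dark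
Reagents that add atoms: N-iodosuccinimide, O=C1CCC(=O)N1I
Why: Electrophilic aromatic substitution (iodination of a phenol with an N-iodoimide under acid catalysis): in 1 the hydroxyl group activates only its ortho and para positions, of which C2 and C4 already carry bromine, so iodine should enter at C6 alone.

Step 2
Reactants: 3 2,4-dibromo-6-iodophenol (two molecules)
Product: 5 1,3,6,8-tetrabromodibenzo-p-dioxin, via open diaryl ether phenolate 4 (not isolated)
Conditions: CuI (10 mol %), picolinic acid (20 mol %), K3PO4 (2 equiv), DMSO, 100 °C, N2; recrystallisation from toluene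
Reagents that add atoms: none
Why: Twofold Ullmann diaryl ether condensation, head to tail: the copper catalyst should engage the C–I bond well ahead of the C–Br bonds, so the phenoxide oxygen of one molecule is joined to the iodine-bearing carbon of the other to give 4, which closes the six-membered dioxin ring in the same way, and the moderate temperature should suppress both para-linked oligomers and Smiles scrambling to the 1,3,7,9-isomer.

Step 3
Reactants: 5 1,3,6,8-tetrabromodibenzo-p-dioxin; 6 4-methoxybenzyl alcohol; 7 iodomethane
Product: 9 1,5-dibromo-2-(3,5-dibromo-2-methoxyphenoxy)-3-[(4-methoxybenzyl)oxy]benzene, via ring-opened potassium phenolate 8 (not isolated)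
Conditions: 6 (1.1 equiv), KN(SiMe3)2 (1.05 equiv), THF, 0 °C; then 5, NMP, rt → 60 °C; then MeI (3 equiv), 0 °C → rt
Reagents that add atoms: 4-methoxybenzyl alcohol, COc1ccc(CO)cc1; iodomethane, CI
Why: Proposed new method: the alkoxide of 6 should add ipso to C4a of 5 (identical with C9a through the inversion centre), the oxygen-bearing carbon that has H-4 as its neighbour and both bromines (C1, C3) meta, to give a Meisenheimer anion whose charge at C10a, C2 and C4 is stabilised inductively by the adjacent C–Br bonds, and collapse breaks C4a–O5 to release phenoxide 8, whose oxygen sits on C5a between an ortho (C6) and a para (C8) bromine. MeI then O-methylates 8 in the same flask (Williamson), so the benzyl-protected oxygen ends up on C2' of ring B and the methyl group on the C1 oxygen of ring A. The closest known reaction types are the SNAr cleavage of halogen-activated diaryl ethers by alkoxides and the ipso attack of the Smiles rearrangement in bromophenoxyphenolates. No ring is closed and no stereocentre is formed. The selectivity needed is attack at C4a/C9a and not at the bromine-flanked C10a/C5a or at a C–Br carbon; it should follow from the lower hindrance at C4a, from the better leaving group (a 2,4-dibromophenoxide type against a 3,5-dibromophenoxide type) and from the symmetry of 5, which turns attack at either C4a or C9a into the same product. A second cleavage should be held back because 8 is an anion and because the alkoxide is used close to one equivalent and is quenched by MeI.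

Step 4
Reactants: 9 1,5-dibromo-2-(3,5-dibromo-2-methoxyphenoxy)-3-[(4-methoxybenzyl)oxy]benzene
Product: 10 3,5-dibromo-2-(3,5-dibromo-2-methoxyphenoxy)phenol
Conditions: CF3CO2H, anisole, CH2Cl2, 0 °C → rt
Reagents that add atoms: none
Why: Acid-mediated SN1 cleavage of an aryl 4-methoxybenzyl ether: CF3CO2H ionises the benzylic C–O bond, anisole captures the 4-methoxybenzyl cation by Friedel–Crafts alkylation, and the methyl ether, the diaryl ether and the four C–Br bonds are inert under these conditions.

Compound list
1 | 2,4-dibromophenol | Oc1ccc(Br)cc1Br | starting material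
2 | N-iodosuccinimide (1-iodopyrrolidine-2,5-dione) | O=C1CCC(=O)N1I | starting material
3 | 2,4-dibromo-6-iodophenol | Oc1c(Br)cc(Br)cc1I | intermediate
4 | potassium 2,4-dibromo-6-(2,4-dibromo-6-iodophenoxy)phenolate | [K+].[O-]c1c(Br)cc(Br)cc1Oc1c(I)cc(Br)cc1Br | intermediate (not isolated)
5 | 1,3,6,8-tetrabromodibenzo-p-dioxin | Brc1cc(Br)c2Oc3cc(Br)cc(Br)c3Oc2c1 | intermediate
6 | 4-methoxybenzyl alcohol | COc1ccc(CO)cc1 | starting material
7 | iodomethane | CI | starting material
8 | potassium 2,4-dibromo-6-{2,4-dibromo-6-[(4-methoxybenzyl)oxy]phenoxy}phenolate | [K+].[O-]c1c(Br)cc(Br)cc1Oc1c(OCc2ccc(OC)cc2)cc(Br)cc1Br | intermediate (not isolated)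
9 | 1,5-dibromo-2-(3,5-dibromo-2-methoxyphenoxy)-3-[(4-methoxybenzyl)oxy]benzene | COc1c(Br)cc(Br)cc1Oc1c(OCc2ccc(OC)cc2)cc(Br)cc1Br | intermediate
10 | 3,5-dibromo-2-(3,5-dibromo-2-methoxyphenoxy)phenol | COc1c(Br)cc(Br)cc1Oc1c(O)cc(Br)cc1Br | target

Total step count: 4
Longest linear sequence: 4 steps (1 → 3 → 5 → 9 → 10)

Steps most likely to fail

Step 3 (new method).
- What may go wrong: the alkoxide may attack a bromine-bearing carbon or the bromine-flanked C10a instead of C4a. It may also deprotonate C2–H between the two bromines, leading to halogen migration or aryne formation. The benzylic alkoxide may transfer hydride and cause debromination, or a second ether cleavage may follow.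
- Fallback, known chemistry only, from 3 to 10 without passing through 5 and 9:
  - O-Methylation of 3 (MeI, K2CO3, acetone) should give 1,5-dibromo-3-iodo-2-methoxybenzene F1.
  - Selective iodine–magnesium exchange (iPrMgCl·LiCl, THF, −40 °C) should give (3,5-dibromo-2-methoxyphenyl)magnesium chloride F2. Trapping with B(OMe)3 should give dimethyl (3,5-dibromo-2-methoxyphenyl)boronate F3, and oxidation (H2O2, NaOH) should give 3,5-dibromo-2-methoxyphenol F4.
  - SNAr of the phenoxide of F4 on commercial 3,5-dibromo-2-fluorobenzaldehyde F5 (K2CO3, DMF, 90 °C), whose fluoride is activated by the ortho formyl group, should give 3,5-dibromo-2-(3,5-dibromo-2-methoxyphenoxy)benzaldehyde F6.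
  - Baeyer–Villiger oxidation (mCPBA, CH2Cl2) should give 3,5-dibromo-2-(3,5-dibromo-2-methoxyphenoxy)phenyl formate F7, and methanolysis (K2CO3, MeOH) rejoins the route at 10.

Step 2.
- What may go wrong: copper may insert into C–Br bonds in competition with C–I, so that chains grow instead of the ring closing. Iodine may be lost by reduction, or Smiles-type isomerisation may occur before the second C–O bond forms.
- Fallback from 1 to 5, with a copper-free SNAr mechanism and no iodine handle:
  - Bromination of 1 at the remaining ortho position (Br2, AcOH, rt) should give 2,4,6-tribromophenol F8.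
  - Its dry potassium salt (K2CO3) is heated at about 280 °C under N2 and should self-condense through potassium 2,4-dibromo-6-(2,4,6-tribromophenoxy)phenolate F9 to 5.
  - The by-product 1,3,7,9-tetrabromodibenzo-p-dioxin F10, formed by Smiles rearrangement, would be removed by fractional crystallisation before the route is rejoined at 5.

Step 4.
- What may go wrong: the benzylic cation may be recaptured by the freed phenol ring (C-alkylation), or ionisation of the hindered ether may be incomplete.
- Fallback from 5 to 10, with a protecting group that leaves without a cation: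
  - The ring opening of step 3 is run with the potassium alkoxide of 2-(trimethylsilyl)ethanol F11 (KN(SiMe3)2, THF–NMP).
  - The intermediate potassium 2,4-dibromo-6-{2,4-dibromo-6-[2-(trimethylsilyl)ethoxy]phenoxy}phenolate F12 is methylated with MeI to {2-[3,5-dibromo-2-(3,5-dibromo-2-methoxyphenoxy)phenoxy]ethyl}trimethylsilane F13.
  - Bu4NF in THF then unmasks the phenol by fluoride-triggered β-elimination, and the route is rejoined at 10.

Further compounds
F1 | step 3 | 1,5-dibromo-3-iodo-2-methoxybenzene | COc1c(Br)cc(Br)cc1I
F2 | step 3 | (3,5-dibromo-2-methoxyphenyl)magnesium chloride | COc1c(Br)cc(Br)cc1[Mg]Cl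
F3 | step 3 | dimethyl (3,5-dibromo-2-methoxyphenyl)boronate | COB(OC)c1cc(Br)cc(Br)c1OC
F4 | step 3 | 3,5-dibromo-2-methoxyphenol | COc1c(Br)cc(Br)cc1O
F5 | step 3 | 3,5-dibromo-2-fluorobenzaldehyde | O=Cc1cc(Br)cc(Br)c1F
F6 | step 3 | 3,5-dibromo-2-(3,5-dibromo-2-methoxyphenoxy)benzaldehyde | COc1c(Br)cc(Br)cc1Oc1c(C=O)cc(Br)cc1Br
F7 | step 3 | 3,5-dibromo-2-(3,5-dibromo-2-methoxyphenoxy)phenyl formate | COc1c(Br)cc(Br)cc1Oc1c(OC=O)cc(Br)cc1Br
F8 | step 2 | 2,4,6-tribromophenol | Oc1c(Br)cc(Br)cc1Br
F9 | step 2 | potassium 2,4-dibromo-6-(2,4,6-tribromophenoxy)phenolate | [K+].[O-]c1c(Br)cc(Br)cc1Oc1c(Br)cc(Br)cc1Br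
F10 | step 2 | 1,3,7,9-tetrabromodibenzo-p-dioxin | Brc1cc(Br)c2Oc3c(Br)cc(Br)cc3Oc2c1
F11 | step 4 | 2-(trimethylsilyl)ethanol | C[Si](C)(C)CCO
F12 | step 4 | potassium 2,4-dibromo-6-{2,4-dibromo-6-[2-(trimethylsilyl)ethoxy]phenoxy}phenolate | [K+].[O-]c1c(Br)cc(Br)cc1Oc1c(OCC[Si](C)(C)C)cc(Br)cc1Br
F13 | step 4 | {2-[3,5-dibromo-2-(3,5-dibromo-2-methoxyphenoxy)phenoxy]ethyl}trimethylsilane | COc1c(Br)cc(Br)cc1Oc1c(OCC[Si](C)(C)C)cc(Br)cc1Br
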